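In 2.0 h this closed flask must bring the electrophile to the asked part reacted, and we seek the charge of free base that just does so.

electrophile 0.50 M; nucleophile 0.500 M; protic impurity 10.0 mM; time 2.0 h

    acid set free + free base ⇌ idle adduct A, settled at all times (K1 = 1.1 L mol⁻¹)
    electrophile + product ⇌ idle adduct B, settled at all times (K2 = 0.92 L mol⁻¹)
    nucleophile + protic impurity → quenched reagent (k3 = 59 L mol⁻¹ h⁻¹)
    electrophile + nucleophile → acid set free + product (k4 = 2.9 L mol⁻¹ h⁻¹)
    acid set free + free base ⇌ salt of the base, settled at all times (K5 = 480 L mol⁻¹)
    nucleophile + acid set free ⇌ protonated nucleophile, settled at all times (K6 = 72 L mol⁻¹)

- the concentration of free base at which the part of the electrophile that has reacted at 2.0 h is just 70%, in M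

- percentages count the electrophile that a species holds: one idle adduct B counts as two
- product is meant together with its idle adduct B
- acid set free is meant together with its idle adduct A
- the amount of free base is what is sought; it is there from the start
- in an amount of product, one idle adduct B counts as one product
- what has gone from electrophile into another species counts as reacted, even if it can come back
- run time (flask): 2.0 h

Let E be the free electrophile and n the free nucleophile. We build a small table with two rows, start and end, and three columns: E, n and their ratio.

Against the nucleophile as charged, the impurity has a half-life of 0.0235 h, far shorter than the run time, so we take its charge off the nucleophile at once. The start row then reads E = 0.50 M, n = 0.490 M, ratio 0.980.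

In the end row, E must be 0.150 M. Counting idle adduct B at balance, that loss of electrophile corresponds to 0.312 M of acid set free in total, bound forms counted.

The rate is 2.9 L mol⁻¹ h⁻¹ times E times n. If we write n as ρ times E, with ρ held constant, and set aside the 0.0379 M of electrophile that idle adduct B holds in the end row, the rate integrates in closed form: the reciprocal of E climbs in a straight line with slope ρ times 2.9 L mol⁻¹ h⁻¹. Reading the E column against the run time then gives ρ, the mean ratio of free nucleophile to free electrophile that the run must keep, 0.805.

If ρ is the mean of the two rows' ratios, the end row's n is 0.0944 M. Since the base binds acid more strongly, we let it take acid first and the nucleophile take the excess, and we set aside any acid that stays unbound. The nucleophile balance then asks for a free base charge of 0.229 M.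

The forecast gave 0.223 M, a little below ours, on the ground that “Protonation must therefore supply the remaining 1.8”.

The simulation gives 0.222 M. In that run 10.9% of the charged free base is still free at 2.00 h, where our count left none. Put back into the closed form for 1.00 h, ρ of 0.805 gives 53.9% of the electrophile used, and the run shows 59.1%.

The numbers were set for the occasion; the result is computed.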